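**Strategy.** The target is a symmetrical diarylmethane. In each ring (ring A and ring B) C1 carries the bridging carbon, C2 and C3 carry bromine, C4 and C5 carry oxygen, and C6 carries hydrogen. Cutting each ring at C2–C3 and C6–C1 exposes a bromoalkynyl carbonyl unit (C1, C2) and a butadiene oxygenated at its two inner carbons (C3 to C6). One twofold Diels–Alder reaction of 1,5-dibromopenta-1,4-diyn-3-one with 2,3-dimethoxybuta-1,3-diene therefore assembles both carbocycles with the bridge carbon, the C2 bromines and all four oxygens in place. The bridging ketone first activates both alkynes, later steers bromination of the derived catechols to C3, and is finally reduced to CH2.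

Key step: step 4

Remark: 2,3-dimethoxybuta-1,3-diene is taken as a catalogue reagent. The bromoalkynes of the route are treated as potentially energetic, light-sensitive electrophiles and are kept cold, dilute and in solution.

**Step 1**
Reactants: 1 trimethylsilylacetylene (2 equiv, both incorporated); 2 ethyl formate
Product: 5 1,5-bis(trimethylsilyl)penta-1,4-diyn-3-ol, via lithium (trimethylsilyl)acetylide 3 (not isolated), via 3-(trimethylsilyl)prop-2-ynal 4 (not isolated)
Conditions: 1 (2.2 equiv), n-BuLi (2.1 equiv), THF, −78 °C; then 2 (1.0 equiv), −78 °C → rt; aq NH4Cl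
Reagents that add atoms: trimethylsilylacetylene (second molecule of 1), C#C[Si](C)(C)C
Why: Deprotonation gives acetylide 3, one molecule of which undergoes acyl substitution on the formate to aldehyde 4 and a second molecule of which then adds 1,2 to that aldehyde, the standard formate route to symmetrical secondary carbinols; the carbinol carbon bears two identical arms and is not a stereocenter.

**Step 2**
Reactants: 5 1,5-bis(trimethylsilyl)penta-1,4-diyn-3-ol
Product: 6 1,5-dibromopenta-1,4-diyn-3-ol
Conditions: NBS (2.2 equiv), AgNO3 (0.2 equiv), acetone, rt, dark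
Reagents that add atoms: N-bromosuccinimide, O=C1CCC(=O)N1Br
Why: AgNO3-catalysed bromodesilylation of alkynylsilanes (through a transient AgC≡CR intermediate that is brominated by NBS) should exchange both C–Si bonds for C–Br under neutral conditions that leave the secondary alcohol untouched.

**Step 3**
Reactants: 6 1,5-dibromopenta-1,4-diyn-3-ol
Product: 7 1,5-dibromopenta-1,4-diyn-3-one
Conditions: activated MnO2 (excess), CH2Cl2, 0 °C → rt; filtration through Celite; solvent exchange to toluene below 20 °C, solution used at once
Reagents that add atoms: none
Why: MnO2 oxidation of a doubly propargylic alcohol is fast, heterogeneous and neutral, so the electrophilic bromoalkynyl ketone should be released without acid, base or nucleophile and be obtained by filtration alone.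

**Step 4**
Reactants: 7 1,5-dibromopenta-1,4-diyn-3-one; 8 2,3-dimethoxybuta-1,3-diene (2 equiv incorporated)
Product: 10 bis(2-bromo-4,5-dimethoxycyclohexa-1,4-dien-1-yl)methanone, via 3-bromo-1-(2-bromo-4,5-dimethoxycyclohexa-1,4-dien-1-yl)prop-2-yn-1-one 9 (not isolated)
Conditions: 8 (3 equiv), toluene, BHT (cat.), 2,6-di-tert-butyl-4-methylpyridine (cat.), 0 °C → rt, then 70 °C, Ar, dark; excess 8 removed in vacuo
Reagents that add atoms: 2,3-dimethoxybuta-1,3-diene (second molecule of 8), COC(=C)C(=C)OC
Why: Two successive concerted, suprafacial, normal-electron-demand [4+2] cycloadditions should take place: the s-cis diene 8, its HOMO raised by the two methoxy groups, adds first to one and then (via 9) to the other bromoalkynyl ketone arm of 7, whose LUMO is lowered by the shared carbonyl. The closest known reaction type is the thermal Diels–Alder reaction of 3-bromopropiolates and alkynyl ketones with 2,3-disubstituted butadienes, which gives 1,4-cyclohexadienes. Ring A and ring B are each closed by an intermolecular [4+2] annulation in which C2–C3 and C6–C1 form in one pericyclic event, the alkyne supplying C1 and C2 and the diene C3 to C6. No stereocenter is created, since every new ring carbon is either sp2 or a CH2 group. Regioselectivity does not arise because 8 is symmetrical; the selectivity needed is cycloaddition in preference to polar addition of the enol ether to the ynone or to the C–Br terminus, which the apolar, buffered medium free of Lewis acid and the linear, unhindered dienophile favour. The second ring closure is secured by excess 8 and by the remaining alkynyl ketone of 9 being far more electron-poor and accessible than the tetrasubstituted bromoalkene of the first ring.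

**Step 5**
Reactants: 10 bis(2-bromo-4,5-dimethoxycyclohexa-1,4-dien-1-yl)methanone
Product: 11 bis(2-bromo-4,5-dimethoxyphenyl)methanone
Conditions: DDQ (2.2 equiv), dry toluene, 0 °C → rt
Reagents that add atoms: none
Why: DDQ dehydrogenation of a 1,4-cyclohexadiene (hydride abstraction from a doubly allylic CH2 next to an enol ether oxygen, then proton loss) should aromatise both rings, driven by the gain in aromaticity, and turn the vinyl bromides into aryl bromides unchanged.

**Step 6**
Reactants: 11 bis(2-bromo-4,5-dimethoxyphenyl)methanone
Product: 12 bis(2-bromo-4,5-dihydroxyphenyl)methanone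
Conditions: BBr3 (6 equiv), CH2Cl2, −78 °C → rt; then H2O
Reagents that add atoms: none
Why: BBr3 ether cleavage (O–B complexation, bromide attack at methyl) should remove all four aryl methyl ethers while the diaryl ketone and the aryl bromides stay inert; the carbonyl is kept because it steers the next step.

**Step 7**
Reactants: 12 bis(2-bromo-4,5-dihydroxyphenyl)methanone
Product: 13 bis(2,3-dibromo-4,5-dihydroxyphenyl)methanone
Conditions: Br2 (2.05 equiv), AcOH, rt
Reagents that add atoms: bromine, BrBr
Why: Electrophilic aromatic bromination of an acyl catechol should occur at C3, ortho to the C4 hydroxyl that lies para to the carbonyl, because C6 is ortho to the deactivating ketone (the pattern known from 3,4-dihydroxybenzaldehyde and vanillin), and the electron-poor catechol should resist oxidation to the o-quinone.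

**Step 8**
Reactants: 13 bis(2,3-dibromo-4,5-dihydroxyphenyl)methanone
Product: 14 bis(2,3-dibromo-4,5-dihydroxyphenyl)methane
Conditions: Et3SiH (6 equiv), CF3CO2H, rt → 50 °C
Reagents that add atoms: none
Why: Ionic hydrogenation should convert the protonated diaryl ketone into the benzhydrol, ionise it to a diarylmethyl cation stabilised by the para hydroxyls at C4 of both rings and deliver a second hydride to give the CH2 bridge, conditions under which aryl bromides and phenols persist.

**Compound list**
1 | trimethylsilylacetylene | C#C[Si](C)(C)C | starting material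
2 | ethyl formate | CCOC=O | starting material
3 | lithium (trimethylsilyl)acetylide | [Li]C#C[Si](C)(C)C | intermediate
4 | 3-(trimethylsilyl)prop-2-ynal | O=CC#C[Si](C)(C)C | intermediate
5 | 1,5-bis(trimethylsilyl)penta-1,4-diyn-3-ol | C[Si](C)(C)C#CC(O)C#C[Si](C)(C)C | intermediate
6 | 1,5-dibromopenta-1,4-diyn-3-ol | OC(C#CBr)C#CBr | intermediate
7 | 1,5-dibromopenta-1,4-diyn-3-one | O=C(C#CBr)C#CBr | intermediate
8 | 2,3-dimethoxybuta-1,3-diene | COC(=C)C(=C)OC | starting material
9 | 3-bromo-1-(2-bromo-4,5-dimethoxycyclohexa-1,4-dien-1-yl)prop-2-yn-1-one | O=C(C#CBr)C1=C(Br)CC(OC)=C(OC)C1 | intermediate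
10 | bis(2-bromo-4,5-dimethoxycyclohexa-1,4-dien-1-yl)methanone | O=C(C1=C(Br)CC(OC)=C(OC)C1)C1=C(Br)CC(OC)=C(OC)C1 | intermediate
11 | bis(2-bromo-4,5-dimethoxyphenyl)methanone | COc1cc(Br)c(cc1OC)C(=O)c1cc(OC)c(OC)cc1Br | intermediate
12 | bis(2-bromo-4,5-dihydroxyphenyl)methanone | O=C(c1cc(O)c(O)cc1Br)c1cc(O)c(O)cc1Br | intermediate
13 | bis(2,3-dibromo-4,5-dihydroxyphenyl)methanone | O=C(c1cc(O)c(O)c(Br)c1Br)c1cc(O)c(O)c(Br)c1Br | intermediate
14 | bis(2,3-dibromo-4,5-dihydroxyphenyl)methane | Oc1cc(Cc2cc(O)c(O)c(Br)c2Br)c(Br)c(Br)c1O | target

Total step count: 8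
Longest linear sequence: 8 steps (steps 1 to 8; diene 8 enters as a purchased reagent in step 4)

**Steps most likely to fail**

Step 4. The bromoalkyne termini may be consumed by non-pericyclic pathways (attack of the enol ether at carbon or at bromine, oligomerisation of the diynone) faster than the second ring closes, or the reaction may stop after one ring. The fallback keeps the twofold cycloaddition but makes the C2–Br bonds only after the rings exist, and it avoids compound 7 altogether. It sets out from 5, which is oxidised with MnO2 in CH2Cl2 to 1,5-bis(trimethylsilyl)penta-1,4-diyn-3-one F1. This robust silyl ynone is heated with excess 8 in toluene at 110–130 °C in a sealed vessel to give bis[4,5-dimethoxy-2-(trimethylsilyl)cyclohexa-1,4-dien-1-yl]methanone F2. DDQ in toluene aromatises it to bis[4,5-dimethoxy-2-(trimethylsilyl)phenyl]methanone F3. Ipso-bromodesilylation with Br2 in CH2Cl2 at 0 °C, at the silylated carbon para to the C5 methoxy group, then returns to the route at 11.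

Step 7. Site control may be lost (bromination at C6 or a third bromine per ring), or bromine may oxidise the catechols to o-quinones. The fallback replaces electrophilic substitution by directed metalation on the methyl ethers. It sets out from 11, which is reduced with Et3SiH in CF3CO2H to bis(2-bromo-4,5-dimethoxyphenyl)methane F4. The C3–H of each ring, the only one flanked by bromine and methoxy, is removed with TMPMgCl·LiCl in THF at −20 to 0 °C to give bis[2-bromo-3-(chloromagnesio)-4,5-dimethoxyphenyl]methane F5. Quenching with 1,2-dibromo-1,1,2,2-tetrachloroethane gives bis(2,3-dibromo-4,5-dimethoxyphenyl)methane F6. BBr3 in CH2Cl2 then returns to the route at 14.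

Step 8. Hydride transfer to the hindered, electron-poor ketone may stall, since the ortho bromines twist the carbonyl out of conjugation, leaving ketone or carbinol unreduced. The fallback splits the reduction into a nucleophilic and an ionic stage. It sets out from 13, which is reduced with excess NaBH4 in THF/MeOH at 0 °C → rt to bis(2,3-dibromo-4,5-dihydroxyphenyl)methanol F7. This carbinol ionises readily in CF3CO2H/CH2Cl2 at 0 °C to the cation stabilised by the para hydroxyls and is trapped by Et3SiH, returning to the route at 14.

**Further compounds**
F1 | step 4 | 1,5-bis(trimethylsilyl)penta-1,4-diyn-3-one | O=C(C#C[Si](C)(C)C)C#C[Si](C)(C)C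
F2 | step 4 | bis[4,5-dimethoxy-2-(trimethylsilyl)cyclohexa-1,4-dien-1-yl]methanone | O=C(C1=C([Si](C)(C)C)CC(OC)=C(OC)C1)C1=C([Si](C)(C)C)CC(OC)=C(OC)C1
F3 | step 4 | bis[4,5-dimethoxy-2-(trimethylsilyl)phenyl]methanone | O=C(c1cc(OC)c(OC)cc1[Si](C)(C)C)c1cc(OC)c(OC)cc1[Si](C)(C)C
F4 | step 7 | bis(2-bromo-4,5-dimethoxyphenyl)methane | COc1cc(Br)c(Cc2cc(OC)c(OC)cc2Br)cc1OC
F5 | step 7 | bis[2-bromo-3-(chloromagnesio)-4,5-dimethoxyphenyl]methane | COc1cc(Cc2cc(OC)c(OC)c([Mg]Cl)c2Br)c(Br)c([Mg]Cl)c1OC
F6 | step 7 | bis(2,3-dibromo-4,5-dimethoxyphenyl)methane | COc1cc(Cc2cc(OC)c(OC)c(Br)c2Br)c(Br)c(Br)c1OC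
F7 | step 8 | bis(2,3-dibromo-4,5-dihydroxyphenyl)methanol | OC(c1cc(O)c(O)c(Br)c1Br)c1cc(O)c(O)c(Br)c1Br
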